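**Retrosynthetic overview**

1. The last bond made is C12–C13 of the enone: the target is cut into the (E)-alkenyl triflate of the fully oxygenated decalin (C12, an aldehyde-derived acceptor carbon) and the acetyl-anion equivalent tributyl(1-ethoxyvinyl)stannane (Pd coupling, then enol-ether hydrolysis).
2. Ring-B oxygenation, backwards: 7β-OH from the 7-ketone; 6α-OAc from α-acetoxylation of that ketone; 8α-OH/7-C=O from α-face dihydroxylation of a Δ7 olefin followed by oxidation.
3. The (E)-alkenyl triflate comes from the C12 aldehyde, which comes from the Δ7 methyl ester, which comes from (+)-sclareolide by acid-mediated lactone opening and dehydration.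
4. Ring order: no ring is built. Rings A and B and C5, C9, C10 come intact from sclareolide (its lactone ring is opened first); C6, C7, C8 are set by substrate control.

Assumption: labdane numbering and α/β descriptors are used. The target SMILES decodes as the normal-labdane series (5S,6R,7S,8S,9R,10S; 5α-H, 10β-CH3, 9β side chain, 6α-OAc, 7β-OH, 8α-OH, 11E), which is the series of (+)-sclareolide.

**Route**

Step 1
Reactants: 1 (+)-sclareolide
Product: 3 methyl 13,14,15,16-tetranorlabd-7-en-12-oate, via Δ7 carboxylic acid 2 (not isolated)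
Conditions: conc. H2SO4, MeOH, rt, 48 h; AgNO3–SiO2 chromatography
Reagents that add atoms: methanol, CO
Why: Acid-mediated alkyl–oxygen opening of the tertiary lactone (E1 dehydration) and Fischer esterification, in which the C8 cation loses H-7 under kinetic conditions to give mainly the endocyclic Δ7 olefin (Δ8(9) and Δ8(17) isomers are removed on AgNO3–silica), leaving C5, C9 and C10 untouched.

Step 2
Reactants: 3 methyl 13,14,15,16-tetranorlabd-7-en-12-oate
Product: 4 13,14,15,16-tetranorlabd-7-en-12-al
Conditions: DIBAL-H (1.1 equiv), toluene, −78 °C; Rochelle salt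
Reagents that add atoms: none
Why: DIBAL-H partial reduction, in which the tetrahedral aluminium hemiacetal is stable at −78 °C and gives the aldehyde only on work-up, with no stereocentre involved.

Step 3
Reactants: 4 13,14,15,16-tetranorlabd-7-en-12-al
Product: 5 (11E)-13,14,15,16-tetranorlabda-7,11-dien-12-yl trifluoromethanesulfonate
Conditions: LiHMDS, THF, −78 °C; PhNTf2, −78 → 0 °C
Reagents that add atoms: N-phenylbis(trifluoromethanesulfonimide), O=S(=O)(N(c1ccccc1)S(=O)(=O)C(F)(F)F)C(F)(F)F
Why: Enol triflate formation from the kinetic lithium enolate, where the Ireland-type transition state of an aldehyde (H on the carbonyl carbon) places the bulky C9 residue trans to O–Li and so gives the (E)-alkenyl triflate, while C9 itself is not deprotonated.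

Step 4
Reactants: 5 (11E)-13,14,15,16-tetranorlabda-7,11-dien-12-yl trifluoromethanesulfonate
Product: 6 (11E)-7α,8α-dihydroxy-13,14,15,16-tetranorlabd-11-en-12-yl trifluoromethanesulfonate
Conditions: OsO4 (5 mol %), NMO, acetone/H2O, rt
Reagents that add atoms: osmium tetroxide (catalytic O carrier), O=[Os](=O)(=O)=O; N-methylmorpholine N-oxide, C[N+]1([O-])CCOCC1; water, O
Why: Upjohn dihydroxylation, in which electrophilic OsO4 selects the electron-rich trisubstituted Δ7 olefin over the electron-poor enol triflate and adds suprafacially from the α face opposite the axial C10 methyl group, setting 8α-OH (8β-CH3) and 7α-OH.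

Step 5
Reactants: 6 (11E)-7α,8α-dihydroxy-13,14,15,16-tetranorlabd-11-en-12-yl trifluoromethanesulfonate
Product: 7 (11E)-8α-hydroxy-7-oxo-13,14,15,16-tetranorlabd-11-en-12-yl trifluoromethanesulfonate
Conditions: IBX, DMSO, rt
Reagents that add atoms: none
Why: IBX oxidation of the secondary 7-OH of a secondary/tertiary 1,2-diol to the α-ketol without glycol cleavage, the tertiary 8α-OH being inert so that C8 keeps its configuration.

Step 6
Reactants: 7 (11E)-8α-hydroxy-7-oxo-13,14,15,16-tetranorlabd-11-en-12-yl trifluoromethanesulfonate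
Product: 10 (11E)-6α-acetoxy-8α-hydroxy-7-oxo-13,14,15,16-tetranorlabd-11-en-12-yl trifluoromethanesulfonate, via bis-silyl enol ether 8 (not isolated), via 8-O-TMS acetoxy ketone 9 (not isolated)
Conditions: TMSOTf, Et3N, CH2Cl2, 0 °C; then Pb(OAc)4, CH2Cl2, −20 °C → rt; then HF·pyridine, THF, 0 °C
Reagents that add atoms: lead(IV) acetate, CC(=O)O[Pb](OC(C)=O)(OC(C)=O)OC(C)=O; trimethylsilyl triflate (atoms in 8 and 9 only), C[Si](C)(C)OS(=O)(=O)C(F)(F)F
Why: Silyl enol ether formation (only C6 is enolisable, and silylation of the tertiary OH prevents α-ketol cleavage) followed by Rubottom-type lead(IV) acetate α-acetoxylation, in which acetate enters C6 from the α face away from the axial β-methyl groups on C4 and C10 to give the equatorial, thermodynamically preferred 6α-acetate.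

Step 7
Reactants: 10 (11E)-6α-acetoxy-8α-hydroxy-7-oxo-13,14,15,16-tetranorlabd-11-en-12-yl trifluoromethanesulfonate
Product: 11 (11E)-6α-acetoxy-7β,8α-dihydroxy-13,14,15,16-tetranorlabd-11-en-12-yl trifluoromethanesulfonate
Conditions: NaBH4, CeCl3·7H2O, MeOH/CH2Cl2, −78 → −40 °C; AcOH quench
Reagents that add atoms: none
Why: Luche-type borohydride reduction of the activated α-acetoxy ketone, in which hydride attacks axially from the α face (the β face is shielded by the axial 8β-methyl group) to give the equatorial 7β-alcohol, while low temperature and a buffered quench suppress 6→7 acetyl migration.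

Step 8
Reactants: 11 (11E)-6α-acetoxy-7β,8α-dihydroxy-13,14,15,16-tetranorlabd-11-en-12-yl trifluoromethanesulfonate; 12 tributyl(1-ethoxyvinyl)stannane
Product: 14 (11E)-6α-acetoxy-7β,8α-dihydroxy-14,15-dinorlabd-11-en-13-one, via 2-ethoxy diene 13 (not isolated)
Conditions: Pd(PPh3)4 (5 mol %), LiCl, THF, 65 °C; then 1 M HCl, THF, rt
Reagents that add atoms: tributyl(1-ethoxyvinyl)stannane 12, CCCC[Sn](CCCC)(CCCC)C(=C)OCC; water, O
Why: Stille coupling with an acetyl-anion equivalent, in which oxidative addition of Pd(0) into the C12–OTf bond, transmetalation of the masked acyl nucleophile and reductive elimination join C12 (a former aldehyde carbon) to C13 (the ketone carbon) with retention of the E geometry, and mild acid hydrolysis of the enol ether then releases the methyl ketone in the presence of the free hydroxyls and the acetate.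

**Compound list**

1 | (+)-sclareolide; 13,14,15,16-tetranorlabdan-12,8α-olide, (3aR,5aS,9aS,9bR) | O=C1C[C@H]2[C@@](C)(CC[C@H]3C(C)(C)CCC[C@]23C)O1 | starting material
2 | 13,14,15,16-tetranorlabd-7-en-12-oic acid; 2-[(1S,4aS,8aS)-2,5,5,8a-tetramethyl-1,4,4a,5,6,7,8,8a-octahydronaphthalen-1-yl]acetic acid | OC(=O)C[C@H]1C(C)=CC[C@H]2C(C)(C)CCC[C@@]21C | intermediate (not isolated)
3 | methyl 13,14,15,16-tetranorlabd-7-en-12-oate | COC(=O)C[C@H]1C(C)=CC[C@H]2C(C)(C)CCC[C@@]21C | intermediate
4 | 13,14,15,16-tetranorlabd-7-en-12-al | O=CC[C@H]1C(C)=CC[C@H]2C(C)(C)CCC[C@@]21C | intermediate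
5 | (11E)-13,14,15,16-tetranorlabda-7,11-dien-12-yl trifluoromethanesulfonate (OTf and C9 trans) | FC(F)(F)S(=O)(=O)O/C=C/[C@H]1C(C)=CC[C@H]2C(C)(C)CCC[C@@]21C | intermediate
6 | (11E)-7α,8α-dihydroxy-13,14,15,16-tetranorlabd-11-en-12-yl trifluoromethanesulfonate (8β-CH3) | FC(F)(F)S(=O)(=O)O/C=C/[C@H]1[C@](C)(O)[C@H](O)C[C@H]2C(C)(C)CCC[C@@]21C | intermediate
7 | (11E)-8α-hydroxy-7-oxo-13,14,15,16-tetranorlabd-11-en-12-yl trifluoromethanesulfonate | FC(F)(F)S(=O)(=O)O/C=C/[C@H]1[C@](C)(O)C(=O)C[C@H]2C(C)(C)CCC[C@@]21C | intermediate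
8 | (11E)-7,8α-bis(trimethylsilyloxy)-13,14,15,16-tetranorlabda-6,11-dien-12-yl trifluoromethanesulfonate | FC(F)(F)S(=O)(=O)O/C=C/[C@H]1[C@](C)(O[Si](C)(C)C)C(O[Si](C)(C)C)=C[C@H]2C(C)(C)CCC[C@@]21C | intermediate (not isolated)
9 | (11E)-6α-acetoxy-7-oxo-8α-(trimethylsilyloxy)-13,14,15,16-tetranorlabd-11-en-12-yl trifluoromethanesulfonate | FC(F)(F)S(=O)(=O)O/C=C/[C@H]1[C@](C)(O[Si](C)(C)C)C(=O)[C@H](OC(C)=O)[C@H]2C(C)(C)CCC[C@@]21C | intermediate (not isolated)
10 | (11E)-6α-acetoxy-8α-hydroxy-7-oxo-13,14,15,16-tetranorlabd-11-en-12-yl trifluoromethanesulfonate | FC(F)(F)S(=O)(=O)O/C=C/[C@H]1[C@](C)(O)C(=O)[C@H](OC(C)=O)[C@H]2C(C)(C)CCC[C@@]21C | intermediate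
11 | (11E)-6α-acetoxy-7β,8α-dihydroxy-13,14,15,16-tetranorlabd-11-en-12-yl trifluoromethanesulfonate | FC(F)(F)S(=O)(=O)O/C=C/[C@H]1[C@](C)(O)[C@@H](O)[C@H](OC(C)=O)[C@H]2C(C)(C)CCC[C@@]21C | intermediate
12 | tributyl(1-ethoxyvinyl)stannane | CCCC[Sn](CCCC)(CCCC)C(=C)OCC | starting material
13 | (11E)-6α-acetoxy-13-ethoxy-14,15-dinorlabda-11,13(16)-diene-7β,8α-diol | C=C(OCC)/C=C/[C@H]1[C@](C)(O)[C@@H](O)[C@H](OC(C)=O)[C@H]2C(C)(C)CCC[C@@]21C | intermediate (not isolated)
14 | (11E)-6α-acetoxy-7β,8α-dihydroxy-14,15-dinorlabd-11-en-13-one; (E)-4-[(1R,2S,3S,4R,4aS,8aS)-4-acetoxy-2,3-dihydroxy-2,5,5,8a-tetramethyldecahydronaphthalen-1-yl]but-3-en-2-one | CC(=O)/C=C/[C@H]1[C@](C)(O)[C@@H](O)[C@H](OC(C)=O)[C@H]2C(C)(C)CCC[C@@]21C | target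

**Step count and risks**

Total step count: 8. Longest linear sequence: 8 steps (1 → 14); stannane 12 is purchased.

The three steps most likely to fail:

Step 3 (aldehyde to (E)-alkenyl triflate). Direct enolisation of 4 may give self-aldol products or a poor E/Z ratio. The fallback sets out from 4 and avoids having a free enolate next to free aldehyde. TMSCl, Et3N, DMF, 80 °C gives the isolable (11E)-12-(trimethylsilyloxy)-13,14,15,16-tetranorlabda-7,11-diene F1, whose E isomer is separated on Et3N-deactivated silica. MeLi in THF at 0 °C then cleaves the O–Si bond to the aldehyde-free lithium enolate, which is triflated with PhNTf2; this comes back to the route at 5. Residual Z material is tolerable because the final enone can be equilibrated to E with catalytic I2.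

Step 6 (α-acetoxylation). Lead(IV) acetate may give low conversion, fragmentation of the ketol or a 6-epimer mixture. The fallback sets out from 7, passes through the same bis-silyl enol ether 8, and introduces oxygen and the acyl group separately. Rubottom oxidation (mCPBA, NaHCO3, CH2Cl2, −20 °C; then HF·pyridine) adds oxygen from the α face and gives (11E)-6α,8α-dihydroxy-7-oxo-13,14,15,16-tetranorlabd-11-en-12-yl trifluoromethanesulfonate F2. Its only acylable (secondary) hydroxyl is acetylated with Ac2O, DMAP, pyridine at 0 °C, which comes back to the route at 10.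

Step 8 (coupling and unmasking). Protodetriflation, sluggish transmetalation on the hindered triflate, or trapping of a Z-enone as a cyclic hemiketal during hydrolysis could lower the yield. The fallback sets out from 11 and brings in the acetyl group as an alkyne. Sonogashira coupling with trimethylsilylacetylene (PdCl2(PPh3)2, CuI, iPr2NH, THF, rt) gives (11E)-6α-acetoxy-16-(trimethylsilyl)-14,15-dinorlabd-11-en-13(16)-yne-7β,8α-diol F3. Gold(I)-catalysed Markovnikov hydration with protodesilylation (Ph3PAuNTf2, H2O, dioxane, 60 °C) then gives the methyl ketone and comes back to the route at the target 14.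

**Further compounds**

F1 | step 3 | (11E)-12-(trimethylsilyloxy)-13,14,15,16-tetranorlabda-7,11-diene | C[Si](C)(C)O/C=C/[C@H]1C(C)=CC[C@H]2C(C)(C)CCC[C@@]21C
F2 | step 6 | (11E)-6α,8α-dihydroxy-7-oxo-13,14,15,16-tetranorlabd-11-en-12-yl trifluoromethanesulfonate | FC(F)(F)S(=O)(=O)O/C=C/[C@H]1[C@](C)(O)C(=O)[C@H](O)[C@H]2C(C)(C)CCC[C@@]21C
F3 | step 8 | (11E)-6α-acetoxy-16-(trimethylsilyl)-14,15-dinorlabd-11-en-13(16)-yne-7β,8α-diol | C[Si](C)(C)C#C/C=C/[C@H]1[C@](C)(O)[C@@H](O)[C@H](OC(C)=O)[C@H]2C(C)(C)CCC[C@@]21C
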